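C1 of the indane core bears 4-hydroxybenzoyl, C2 bears 4-hydroxyphenyl, C3 bears 3,5-dihydroxyphenyl, and C3a lies next to the C4 hydroxyl. The SMILES decodes to the all-cis (1R,2R,3R) triad: H1, H2 and H3 share one face, and C1 is alpha to the aryl ketone. H1 and H2 are therefore the pair that H2 adds syn across a C1=C2 indene enone on the face away from the C3 aryl, and all six oxygens are phenols that can travel as benzyl ethers.
14 ⇒ hexa-O-benzyl indene enone 13 (C3 the only stereocentre) in one Pd/C operation; 13 ⇒ enol triflate 10 + CO + arylstannane 12 (carbonyl carbon placed on C1).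
10 ⇒ trans-2,3-diarylindanone 8 ⇒ (R)-3-arylindanone 6 + aryl bromide 7 (C2–aryl bond by ketone α-arylation; the C2 centre is erased again in 10).
6 ⇒ 2'-bromochalcone 5 by asymmetric reductive Heck closure (C3–C3a bond, sets C3); 5 ⇒ bromoketone 2 + aldehyde 3.
Ring order: all benzene rings are bought; the five-membered ring is the only ring made (step 3), is then substituted at C2 and C1, and is saturated last.

Key step: step 8

Remark on numbering: ring atoms carry the indane numbering of the target in every intermediate. In the systematic names of indenes 10 and 13 the sp3 carbon is locant 1; this is C3 in the text.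
Assumption: the sense of induction of the biaryl bisphosphine on this tetra-oxygenated chalcone cannot be predicted with certainty. The (S)-ligand is written. A pilot run with chiral HPLC and chiroptical correlation fixes the antipode, and the (R)-ligand is used if the pilot gives ent-6.

Step 1
Reactants: 1 3',5'-bis(benzyloxy)acetophenone
Product: 2 2'-bromo-3',5'-bis(benzyloxy)acetophenone
Conditions: NBS (1.05 equiv), MeCN, 0 °C → rt, dark
Reagents that add atoms: N-bromosuccinimide, O=C1CCC(=O)N1Br
Why: Electrophilic aromatic bromination with NBS in polar MeCN in the dark follows the ionic path, so the position ortho to one and para to the other benzyloxy group (C2') should be attacked in preference to the doubly flanked C4', the acetyl CH3 and the benzylic CH2 groups, which need enolisation or radical conditions.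

Step 2
Reactants: 2 2'-bromo-3',5'-bis(benzyloxy)acetophenone; 3 3,5-bis(benzyloxy)benzaldehyde
Product: 5 (E)-1-[3,5-bis(benzyloxy)-2-bromophenyl]-3-[3,5-bis(benzyloxy)phenyl]prop-2-en-1-one, via racemic aldol adduct 1-[3,5-bis(benzyloxy)-2-bromophenyl]-3-[3,5-bis(benzyloxy)phenyl]-3-hydroxypropan-1-one 4 (not isolated)
Conditions: aq KOH, EtOH–THF, rt; product collected by crystallisation
Reagents that add atoms: none
Why: In this Claisen–Schmidt condensation the methyl ketone enolate adds to the non-enolisable aldehyde and aldol 4 loses water by E1cB to give the conjugated E-enone, while the aryl bromide and benzyl ethers are inert to hydroxide at room temperature.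

Step 3
Reactants: 5 (E)-2'-bromochalcone carrying four benzyloxy groups
Product: 6 (3R)-4,6-bis(benzyloxy)-3-[3,5-bis(benzyloxy)phenyl]-2,3-dihydro-1H-inden-1-one
Conditions: Pd(OAc)2 (5 mol %), (S)-3,5-Xyl-MeO-BIPHEP (6 mol %), i-Pr2NEt (3 equiv), HCO2H (1.5 equiv, slow addition), ethylene glycol–1,4-dioxane, 90 °C; ee checked by chiral HPLC and raised by recrystallisation
Reagents that add atoms: none
Why: This is the asymmetric reductive Heck cyclisation (intramolecular conjugate arylation) known for turning 2'-halochalcones into 3-arylindanones, in which oxidative addition to C–Br, bromide dissociation aided by the glycol/ammonium medium, enantio-determining 5-endo migratory insertion that bonds C3a to the enone β-carbon, and release of the palladium enolate by protonation/formate reduction instead of β-hydride elimination follow one another, so that the chiral bisphosphine alone sets C3 as R.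

Step 4
Reactants: 6 (3R)-3-arylindanone; 7 1-(benzyloxy)-4-bromobenzene
Product: 8 (2R,3R)-4,6-bis(benzyloxy)-3-[3,5-bis(benzyloxy)phenyl]-2-[4-(benzyloxy)phenyl]-2,3-dihydro-1H-inden-1-one (2,3-trans)
Conditions: 7 (1.1 equiv), Pd2(dba)3 (2.5 mol %), t-Bu3P·HBF4 (6 mol %), NaOt-Bu (1.5 equiv), toluene, 60 °C; aq NH4Cl
Reagents that add atoms: none
Why: Palladium-catalysed ketone α-arylation is known on 3-aryl-1-indanones, where only C2 is enolisable, the acidic C2–H of the product equilibrates to the trans isomer (immaterial here), a second arylation is blocked sterically, and C3, being β to the carbonyl and not enolisable, keeps its configuration.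

Step 5
Reactants: 8 trans-2,3-diarylindanone
Product: 10 (1R)-5,7-bis(benzyloxy)-1-[3,5-bis(benzyloxy)phenyl]-2-[4-(benzyloxy)phenyl]-1H-inden-3-yl trifluoromethanesulfonate (triflate on C1, C1=C2 double bond, C3 arrangement as in 8), via potassium enolate of 8 (C1–O–, C1=C2, C3 arrangement as in 8) 9 (not isolated)
Conditions: KHMDS (0.98 equiv), THF, −78 °C; N-(5-chloro-2-pyridyl)bis(trifluoromethanesulfonimide) (1.1 equiv), −78 °C; pH 7 phosphate buffer added cold; neutral silica
Reagents that add atoms: N-(5-chloro-2-pyridyl)bis(trifluoromethanesulfonimide), FC(F)(F)S(=O)(=O)N(c1ccc(Cl)cn1)S(=O)(=O)C(F)(F)F; KHMDS, [K+].C[Si](C)(C)[N-][Si](C)(C)C (potassium in intermediate 9 only)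
Why: Enol triflation of a regiodefined ketone enolate (only C2–H is available) with a triflimide that O-sulfonylates at −78 °C erases C2 on purpose, and slightly less than one equivalent of base plus a cold buffered quench leave nothing able to remove the now indenylic C3–H, so C3 should be retained.

Step 6
Reactants: 7 1-(benzyloxy)-4-bromobenzene
Product: 12 tributyl[4-(benzyloxy)phenyl]stannane, via [4-(benzyloxy)phenyl]lithium 11 (not isolated)
Conditions: n-BuLi (1.05 equiv), THF, −78 °C; Bu3SnCl (1.1 equiv), −78 °C → rt
Reagents that add atoms: tributyltin chloride, CCCC[Sn](Cl)(CCCC)CCCC; n-butyllithium, [Li]CCCC (lithium in intermediate 11 only)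
Why: Bromine–lithium exchange at −78 °C is faster than benzylic deprotonation (so no Wittig rearrangement is expected), and the aryllithium is captured by substitution at tin.

Step 7
Reactants: 10 indenyl enol triflate; 12 tributyl[4-(benzyloxy)phenyl]stannane
Product: 13 [(1S)-5,7-bis(benzyloxy)-1-[3,5-bis(benzyloxy)phenyl]-2-[4-(benzyloxy)phenyl]-1H-inden-3-yl][4-(benzyloxy)phenyl]methanone (hexa-O-benzyl caraphenol C; same spatial arrangement at C3 as in 6, the CIP label changes to S only because C3a now outranks C2)
Conditions: 12 (1.2 equiv), Pd(PPh3)4 (5 mol %), LiCl (3 equiv), CO (3 atm), THF, 55 °C; base-free work-up (hexane/MeCN partition for tin residues, quick neutral silica); used promptly, ee checked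
Reagents that add atoms: carbon monoxide, [C-]#[O+]
Why: In the carbonylative Stille coupling of a vinyl triflate, LiCl-assisted oxidative addition, CO insertion into the hindered vinyl–Pd bond (faster under CO pressure than the slow aryl transfer from tin), transmetalation and reductive elimination give the aryl vinyl ketone with the new carbonyl carbon on C1, and since the medium contains no base the vinylogously acidic C3–H should survive.

Step 8
Reactants: 13 hexa-O-benzyl caraphenol C
Product: 14 (1R,2R,3R)-all-cis [3-(3,5-dihydroxyphenyl)-4,6-dihydroxy-2-(4-hydroxyphenyl)-2,3-dihydro-1H-inden-1-yl](4-hydroxyphenyl)methanone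
Conditions: H2 (1 atm, stopped at 7 equiv uptake), 10 % Pd/C (neutral, pre-washed), THF–MeOH 1:1, rt; Celite filtration under N2, evaporation below 30 °C, Sephadex LH-20 (MeOH); no base, no Lewis acid
Reagents that add atoms: none
Why: The step is a heterogeneous hydrogenation by the Horiuti–Polanyi mechanism, in which 13 adsorbs on palladium through the C1=C2 π-bond and two surface hydrogens pass to C2 and C1 on the adsorbed face (syn addition), while the six ArO–CH2Ph bonds are hydrogenolysed on the same catalyst to phenols and toluene, the order of the two events being immaterial. The closest known reaction type is the Pd/C syn-hydrogenation of 2,3-diarylindenones and 1-substituted 1H-indenes to cis-indanones and cis-indanes from the face opposite the ring substituent, merged here with routine O-debenzylation. No ring is closed, since the planar indene ring simply becomes the indane. C2 and C1 are both controlled by C3, the only stereocentre of 13, whose aryl group stands over one face so that adsorption occurs on the face carrying H3 and H1, H2 and H3 end up together, which is the all-cis (1R,2R,3R) isomer. A suprafacial Pd–H shift of the double bond to C2=C3, or a 1,4-addition followed by ketonisation of the enol from the open face, should funnel into the same isomer. The step needs π-facial selectivity (secured by the C3 aryl), chemoselectivity for C=C and O–Bn over C=O (secured by the hindered, para-oxygenated aryl ketone and by stopping at the calculated uptake) and survival of the kinetic, epimerisable cis C1 centre (secured by neutral solvent, neutral catalyst and a base-free isolation with no later step).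

Compound list
1 | 3',5'-bis(benzyloxy)acetophenone | CC(=O)c1cc(OCc2ccccc2)cc(OCc2ccccc2)c1 | starting material
2 | 2'-bromo-3',5'-bis(benzyloxy)acetophenone | CC(=O)c1cc(OCc2ccccc2)cc(OCc2ccccc2)c1Br | intermediate
3 | 3,5-bis(benzyloxy)benzaldehyde | O=Cc1cc(OCc2ccccc2)cc(OCc2ccccc2)c1 | starting material
4 | racemic aldol adduct, 1-[3,5-bis(benzyloxy)-2-bromophenyl]-3-[3,5-bis(benzyloxy)phenyl]-3-hydroxypropan-1-one | O=C(CC(O)c1cc(OCc2ccccc2)cc(OCc2ccccc2)c1)c1cc(OCc2ccccc2)cc(OCc2ccccc2)c1Br | intermediate (not isolated)
5 | (E)-1-[3,5-bis(benzyloxy)-2-bromophenyl]-3-[3,5-bis(benzyloxy)phenyl]prop-2-en-1-one | O=C(/C=C/c1cc(OCc2ccccc2)cc(OCc2ccccc2)c1)c1cc(OCc2ccccc2)cc(OCc2ccccc2)c1Br | intermediate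
6 | (3R)-4,6-bis(benzyloxy)-3-[3,5-bis(benzyloxy)phenyl]indan-1-one | O=C1c2cc(OCc3ccccc3)cc(OCc3ccccc3)c2[C@@H](c2cc(OCc3ccccc3)cc(OCc3ccccc3)c2)C1 | intermediate
7 | 1-(benzyloxy)-4-bromobenzene | Brc1ccc(OCc2ccccc2)cc1 | starting material
8 | (2R,3R)-trans-4,6-bis(benzyloxy)-3-[3,5-bis(benzyloxy)phenyl]-2-[4-(benzyloxy)phenyl]indan-1-one | O=C1c2cc(OCc3ccccc3)cc(OCc3ccccc3)c2[C@@H](c2cc(OCc3ccccc3)cc(OCc3ccccc3)c2)[C@@H]1c1ccc(OCc2ccccc2)cc1 | intermediate
9 | potassium enolate of 8 (C3 arrangement unchanged) | [K+].[O-]C1=C(c2ccc(OCc3ccccc3)cc2)[C@H](c2cc(OCc3ccccc3)cc(OCc3ccccc3)c2)c2c(OCc3ccccc3)cc(OCc3ccccc3)cc21 | intermediate (not isolated)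
10 | (1R)-5,7-bis(benzyloxy)-1-[3,5-bis(benzyloxy)phenyl]-2-[4-(benzyloxy)phenyl]-1H-inden-3-yl triflate | FC(F)(F)S(=O)(=O)OC1=C(c2ccc(OCc3ccccc3)cc2)[C@H](c2cc(OCc3ccccc3)cc(OCc3ccccc3)c2)c2c(OCc3ccccc3)cc(OCc3ccccc3)cc21 | intermediate
11 | [4-(benzyloxy)phenyl]lithium | [Li]c1ccc(OCc2ccccc2)cc1 | intermediate (not isolated)
12 | tributyl[4-(benzyloxy)phenyl]stannane | CCCC[Sn](CCCC)(CCCC)c1ccc(OCc2ccccc2)cc1 | intermediate
13 | hexa-O-benzyl caraphenol C, (1S)-1H-inden-3-yl aryl ketone | O=C(c1ccc(OCc2ccccc2)cc1)C1=C(c2ccc(OCc3ccccc3)cc2)[C@H](c2cc(OCc3ccccc3)cc(OCc3ccccc3)c2)c2c(OCc3ccccc3)cc(OCc3ccccc3)cc21 | intermediate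
14 | [3-(3,5-dihydroxyphenyl)-4,6-dihydroxy-2-(4-hydroxyphenyl)-2,3-dihydro-1H-inden-1-yl](4-hydroxyphenyl)methanone, all-cis (1R,2R,3R) | O=C(c1ccc(O)cc1)[C@H]1c2cc(O)cc(O)c2[C@@H](c2cc(O)cc(O)c2)[C@H]1c1ccc(O)cc1 | target

Total step count: 8. Longest linear sequence: 7 (steps 1, 2, 3, 4, 5, 7, 8; step 6 is the side branch).

Steps most likely to fail

Step 8.
- **What may go wrong:** the tetrasubstituted, heavily arylated double bond may saturate too slowly, so that forcing conditions start to reduce the ketone. Facial selectivity may erode on the surface. The strained cis C1 centre may epimerise on basic sites of the support.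
- **Fallback:** it sets out from 13 and separates the two tasks under catalyst control. A homogeneous cationic iridium phosphinooxazoline (BArF) catalyst is used, with its antipode matched to the substrate bias, in CH2Cl2 at 50–100 bar H2. This catalyst type is known to syn-hydrogenate tetrasubstituted indenes and enones and leaves benzyl ethers and aryl ketones untouched. It should give the hexa-O-benzyl derivative F1 of the target. A short, separate neutral hydrogenolysis (Pd/C, H2 1 atm, THF–MeOH) then returns to the route at 14.

Step 7.
- **What may go wrong:** direct, non-carbonylative aryl transfer may compete. The hindered triflate may turn over sluggishly. C3 may racemise by proton shift during prolonged heating.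
- **Fallback:** it sets out from 10 and brings the carbonyl carbon in with the electrophile instead of CO. Palladium-catalysed stannylation (Me3SnSnMe3, Pd(PPh3)4, LiCl, THF, 60 °C) should give the indenyl trimethylstannane F2. Base-free Stille acylation follows with commercial 4-(benzyloxy)benzoyl chloride (O=C(Cl)c1ccc(OCc2ccccc2)cc1; Pd2(dba)3, tri(2-furyl)phosphine, THF, 50 °C) and returns to the route at 13.

Step 3.
- **What may go wrong:** oxidative addition to the electron-rich, doubly ortho-substituted bromide may be slow. Formate may cause hydrodebromination or enone reduction. The neighbouring benzyl ether may undergo intramolecular C–H arylation. The ee may be low if the neutral, bromide-bound pathway operates.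
- **Fallback:** it sets out from 5 and changes the metal and the polarity of the aryl partner. Miyaura borylation (B2pin2, PdCl2(dppf), KOAc, dioxane, 85 °C) should give the 2'-pinacolboryl chalcone F3. Rhodium(I)-catalysed asymmetric intramolecular 1,4-addition follows ([Rh(C2H4)2Cl]2, MonoPhos-type phosphoramidite of the antipode giving 3R, aq K3PO4, toluene). This reaction is known to convert such boryl chalcones into 3-arylindanones, and it returns to the route at 6.

Further compounds
F1 | step 8 | hexa-O-benzyl derivative of the target, all-cis (1R,2R,3R) | O=C(c1ccc(OCc2ccccc2)cc1)[C@H]1c2cc(OCc3ccccc3)cc(OCc3ccccc3)c2[C@@H](c2cc(OCc3ccccc3)cc(OCc3ccccc3)c2)[C@H]1c1ccc(OCc2ccccc2)cc1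
F2 | step 7 | [(1R)-5,7-bis(benzyloxy)-1-[3,5-bis(benzyloxy)phenyl]-2-[4-(benzyloxy)phenyl]-1H-inden-3-yl]trimethylstannane | C[Sn](C)(C)C1=C(c2ccc(OCc3ccccc3)cc2)[C@H](c2cc(OCc3ccccc3)cc(OCc3ccccc3)c2)c2c(OCc3ccccc3)cc(OCc3ccccc3)cc21
F3 | step 3 | (E)-1-[3,5-bis(benzyloxy)-2-(4,4,5,5-tetramethyl-1,3,2-dioxaborolan-2-yl)phenyl]-3-[3,5-bis(benzyloxy)phenyl]prop-2-en-1-one | O=C(/C=C/c1cc(OCc2ccccc2)cc(OCc2ccccc2)c1)c1cc(OCc2ccccc2)cc(OCc2ccccc2)c1B1OC(C)(C)C(C)(C)O1
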